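## The problem

Compound 18 is an isoflavone: rings A and C form a 5,7-dihydroxy-4H-chromen-4-one, and C3 of ring C carries ring B, which is fused through O2' and C3' to a 2H-pyran (ring D). Ring B is therefore a 1,2,3,4-tetrasubstituted benzene whose two oxygen atoms have different fates (O2' inside ring D, O4' a free phenol), so they must be told apart early and without ambiguity. The only stereocentre is the quaternary C2'' of ring D, which bears methyl, hydroxymethyl, the ring oxygen and the vinylic C3''. No other stereocentre can direct or correct it, so a chiral catalyst has to set it in the (S) sense; once set, it can be lost only by ionisation of the tertiary allylic C–O bond. The C3''=C4'' double bond is an electron-rich styrene flanked by two oxygen-bearing ring carbons. It rules out hydrogenolysis, boron halides and hot strong acid, so every protecting group must fall under mild acid at the end. The feature that opens a short route is ring A: it is a phloroglucinol whose C4a carries the C4 carbonyl. That is the Claisen-folded form of a 3,5,7-triketo acid in which chain carbon 6 has bonded to chain carbon 1 (the C4a–C5 bond), with C4, C3 and ring B as the starter arylacetyl unit. The first five carbons of such a chain are stable when locked as a 4-hydroxy-2-pyrone, so ring A can be grown on the ring B side chain and then folded, leaving only C2 of ring C to add.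

## Retrosynthesis

**18 from 17.** The last operation removes two protecting groups only: the MOM ether on O4' and a TBS ether on the primary hydroxyl. The ring A hydroxyls are never protected, because they are formed free late in the route. A silyl ether is preferred to a second MOM group on the primary alcohol, since an alkyl MOM ether would need acid strong enough to protonate the chromene double bond. The forward step asks only for dilute methanolic acid near room temperature.

**17 from 15.** Cutting O1–C2 and C2–C3 removes the one-carbon unit C2 and leaves the deoxybenzoin 15. The neighbouring cut, a cross-coupling between a 3-halochromone and a ring B organometallic, would bring ring A in ready-made and would need a metallated, fully substituted ring B. The deoxybenzoin route asks only that the methylene between the ketone and ring B condense with an amide acetal (enaminone 16) and that an ortho phenol then close ring C. Both ortho phenols of 15 are equivalent, so there is no regiochemical question.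

**15 from 13.** This is the key disconnection: the C4a–C5 bond of ring A is cut. Ring A opens to the triketo ester 14, which is written back to its stable enol lactone, the 6-(2-oxoalkyl)-4-hydroxy-2-pyrone 13. Against a Friedel–Crafts or Hoesch acylation of phloroglucinol, this avoids the strong Lewis acids that the chromene and the acetal cannot bear. It also delivers ring A already acylated at the right carbon. The forward reaction must fold 14 in the Claisen and not the aldol sense, which is what magnesium methoxide is known to do with this class of pyrone.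

**13 from 11 and 12.** The bond between the side-chain ketone carbon and the pyrone's exocyclic methylene is cut. This gives commercial triacetic acid lactone 12 as its dianion and an activated arylacetic acid, chosen as the Weinreb amide 11. An ester would also serve, but its α-hydrogens are more acidic and its ketone product would be freed in the presence of base. The amide is less prone to proton transfer and holds the adduct as a chelate until work-up. The forward step needs C-acylation at the 6-methyl carbon of the dianion, the established site of its reactions with electrophiles.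

**11 from 10.** Ring D is opened at C3''=C4'' by a metathesis disconnection to the styrene and the vinyl group on the quaternary carbon of 10. This cut is preferred to closing ring D through the aryl ether oxygen because it leaves the stereocentre to be set in an open-chain ether, where catalyst control is available. The forward reaction forms a six-membered ring with a cis alkene and loses ethene.

**10 from 9, and 9 from 7 and 8.** After removal of the silyl group, the tertiary aryl ether C2''–O bond is cut. The stereocentre then comes from racemic isoprene monoepoxide 8 and the phenol 7 by palladium-catalysed asymmetric allylic etherification. The etherification is placed on the vinylphenol 7 and not on its aldehyde precursor 6, because the phenoxide of a salicylaldehyde is a better leaving group and would invite re-ionisation of the product. The forward step must deliver the phenoxide to the more substituted allyl terminus with ligand control of the face.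

**7 from 6, and 6 from 4.** The vinyl group comes from the aldehyde of 6 by methylenation. The formyl carbon is introduced at C3' of 4 by magnesium-mediated ortho-formylation, which passes through the hydroxymethyl stage 5. In 4 the only free position ortho to the phenol is C3', because the other ortho carbon carries the side chain, so the four contiguous substituents of ring B are set without a selectivity problem.

**4 from 3, 3 from 2, and 2 from 1.** The Weinreb amide and the free ortho phenol of 4 arise together by aminolysis of the lactone 3. That lactone is the MOM ether of 2, the lactone of commercial 2,4-dihydroxyphenylacetic acid 1. Lactonisation engages only the ortho hydroxyl, so the two ring B oxygens are differentiated by constitution and not by selective protection. The alternative of attaching the two-carbon side chain late, by palladium-catalysed arylation of an acetate enolate with an aryl bromide, was set aside for two reasons. It would require the two phenols to be distinguished next to a halogen with no reliable bias, and it costs a step that 1 makes unnecessary.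

## Roads not taken

**Alternative 1:** Ring B is made last, on a finished chromone, by an aromatic annulation. The cut removes the C1'–C2', C2'–C3' and C4'–C5' bonds. In the forward sense the diazo enone A1 undergoes photochemical Wolff rearrangement, and the ketene that results adds to the silyloxyalkyne A2. Four-electron ring opening and six-electron ring closure then give the resorcinol monosilyl ether A3.

- **Merits.** The route is convergent. The substitution pattern of ring B and the distinction between O2' (free) and O4' (silylated) follow from the pericyclic sequence. The stereocentre comes from an enantiopure epoxide and would be transferred with inversion when O2' later opens it at the tertiary carbon.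
- **Weak points.** The chromone of A1 absorbs in the region needed for the Wolff step, and its C2=C3 bond is open to photocycloaddition. A2 carries an epoxide through ynolate chemistry. After the key step ring D still has to be closed and then dehydrogenated at C3''–C4'' next to free phenols, an oxidation that electron-rich rings A and B may not tolerate.
- **Comparison.** Alternative 1 is the more convergent plan and is better at fixing the ring B pattern. The chosen plan sets against it a key step of a known type, a ring D that is complete with its double bond before the core is built, and an endgame of two mild steps.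

**Alternative 2:** This plan cuts the C3'–C4'' bond of ring D. In the forward sense the aryl propargyl ether A4 cyclises with Ph3PAuNTf2, the arene carbon between the two oxygens adding to the terminal alkyne carbon (6-endo) to give the chromene aldehyde A5.

- **Merits.** The stereocentre is bought or made as a tertiary propargylic alcohol and is fixed before the ring is closed. The cyclisation is catalytic and mild, and its regiochemistry is forced because the other ortho position carries the formyl group. In setting the stereocentre this road is arguably safer than a catalytic asymmetric etherification of a hindered phenol.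
- **Weak points.** A4 cannot be made by copper-catalysed propargylation without racemisation, so a hindered tertiary alkoxide would have to displace an activated aryl fluoride. The enantiopure alcohol needs its own synthesis or resolution. A5 is an aldehyde one carbon short of the arylacetyl unit, so several homologation steps follow before rings A and C can be addressed, and for those this plan offers nothing new.
- **Comparison.** The chosen plan sets against it the use of cheap racemic 8, a side chain that is present from the first step, and a single operation that builds ring A. The alkyne cyclisation is kept in reserve as the fallback for step 6.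

**Alternative 3:** This plan cuts C3–C4 and O1–C2 and brings ring A in intact. The arylacetaldehyde A6 is converted into its morpholine enamine A7, which is C-acylated by the acid chloride A8. Methanolic K2CO3 then frees an ortho phenoxide that displaces morpholine to give the isoflavone A9.

- **Merits.** The route is convergent, ring C closes in one flask, and no separate one-carbon insertion is needed. In step count after the ring B fragment it is shorter than the chosen plan by about one step.
- **Weak points.** A6 is an electron-rich, easily enolised aldehyde that tends to self-condense. A8 is a doubly ortho-substituted aroyl chloride whose acetates can migrate or be attacked. C-acylation of an aldehyde enamine by so hindered an electrophile competes with N-acylation and ketene formation.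
- **Comparison.** Alternative 3 wins on convergence and step count. The chosen plan sets against it a key step with close analogy (magnesium methoxide folding of 6-(2-oxoalkyl)-4-hydroxy-2-pyrones), intermediates that are stable amides and pyrones instead of an arylacetaldehyde, and a ring A that needs no protection at any stage.

Key step: step 10

Assumption: the (R,R) ligand of step 6 is taken to give the (S) ether by analogy with additions of oxygen pronucleophiles to this epoxide; if the sense proves opposite, the (S,S) ligand is used and nothing else changes.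

## Route

Step 1
Reactants: 1 2,4-dihydroxyphenylacetic acid
Product: 2 6-hydroxy-1-benzofuran-2(3H)-one
Conditions: TsOH·H2O (cat.), toluene, reflux, Dean–Stark
Reagents that add atoms: none
Why: Acid-catalysed lactonisation (intramolecular Fischer esterification); only the ortho hydroxyl can reach the carboxyl through a five-membered ring, so the two phenols are differentiated by constitution, and removal of water drives the reaction.

Step 2
Reactants: 2 6-hydroxy-1-benzofuran-2(3H)-one
Product: 3 6-(methoxymethoxy)-1-benzofuran-2(3H)-one
Conditions: MOMCl, iPr2NEt, CH2Cl2, 0 °C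
Reagents that add atoms: chloromethyl methyl ether (MOMCl), COCCl
Why: O-alkylation of the single free phenol under amine base; the hindered amine at 0 °C should engage the phenolic O–H much faster than the lactone C–H, and the MOM group is small, base-stable and able to coordinate magnesium in step 4.

Step 3
Reactants: 3 6-(methoxymethoxy)-1-benzofuran-2(3H)-one
Product: 4 2-[2-hydroxy-4-(methoxymethoxy)phenyl]-N-methoxy-N-methylacetamide
Conditions: MeNH(OMe)·HCl, AlMe3, CH2Cl2, 0 °C to rt; then cold 1 M HCl
Reagents that add atoms: N,O-dimethylhydroxylamine hydrochloride, CNOC.Cl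
Why: Weinreb aminolysis of a lactone; the aluminium amide attacks the acyl carbon of the strained aryl ester, which releases the ortho phenol and installs the N-methoxy-N-methylamide needed in step 9 in one operation.

Step 4
Reactants: 4 2-[2-hydroxy-4-(methoxymethoxy)phenyl]-N-methoxy-N-methylacetamide
Product: 6 2-[3-formyl-2-hydroxy-4-(methoxymethoxy)phenyl]-N-methoxy-N-methylacetamide, via hydroxymethylphenol 5 (not isolated)
Conditions: MgCl2, Et3N, (CH2O)n, MeCN, reflux; then cold 1 M HCl
Reagents that add atoms: paraformaldehyde (source of formaldehyde), C=O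
Why: Magnesium-mediated ortho-formylation of a phenol; the magnesium phenoxide adds formaldehyde at the ortho carbon inside a chelate and the benzylic alkoxide 5 is oxidised by a second formaldehyde through hydride transfer; C3 is the only free ortho position, so the regiochemistry is fixed by the substrate.

Step 5
Reactants: 6 2-[3-formyl-2-hydroxy-4-(methoxymethoxy)phenyl]-N-methoxy-N-methylacetamide
Product: 7 2-[3-ethenyl-2-hydroxy-4-(methoxymethoxy)phenyl]-N-methoxy-N-methylacetamide
Conditions: Ph3PCH3Br (2.5 equiv), KOtBu (2.4 equiv), THF, 0 °C to rt
Reagents that add atoms: methyltriphenylphosphonium bromide, C[P+](c1ccccc1)(c1ccccc1)c1ccccc1.[Br-]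
Why: Wittig methylenation; one equivalent of ylide is spent on the phenol and the second converts the aldehyde of the phenoxide, as is usual for salicylaldehydes, while the amide does not react at this temperature; the styrene is used without delay.

Step 6
Reactants: 7 2-[3-ethenyl-2-hydroxy-4-(methoxymethoxy)phenyl]-N-methoxy-N-methylacetamide; 8 2-methyl-2-vinyloxirane (racemic isoprene monoepoxide)
Product: 9 2-[3-ethenyl-2-{[(2S)-1-hydroxy-2-methylbut-3-en-2-yl]oxy}-4-(methoxymethoxy)phenyl]-N-methoxy-N-methylacetamide
Conditions: 8 (1.3 equiv), Pd2(dba)3·CHCl3 (1.5 mol %), N,N'-[(1R,2R)-cyclohexane-1,2-diyl]bis[2-(diphenylphosphanyl)benzamide] (4.5 mol %), CH2Cl2, rt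
Reagents that add atoms: none
Why: Asymmetric allylic etherification of the Tsuji–Trost type run as a dynamic kinetic asymmetric transformation; zerovalent palladium opens racemic 8 to a π-allyl complex whose alkoxide deprotonates the phenol and returns the phenoxide to the adjacent, more substituted allyl terminus, and since the two diastereomeric π-allyl complexes interconvert faster than they are attacked, the ligand alone selects the face and sets the quaternary C–O stereocentre as (S).

Step 7
Reactants: 9 2-[3-ethenyl-2-{[(2S)-1-hydroxy-2-methylbut-3-en-2-yl]oxy}-4-(methoxymethoxy)phenyl]-N-methoxy-N-methylacetamide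
Product: 10 2-[2-{[(2S)-1-{[tert-butyl(dimethyl)silyl]oxy}-2-methylbut-3-en-2-yl]oxy}-3-ethenyl-4-(methoxymethoxy)phenyl]-N-methoxy-N-methylacetamide
Conditions: TBSCl, imidazole, DMF, rt
Reagents that add atoms: tert-butyl(chloro)dimethylsilane (TBSCl), CC(C)(C)[Si](C)(C)Cl
Why: Imidazole-promoted silylation of the only hydroxyl; the primary TBS ether should survive metathesis, amide bases and methoxide and falls with the MOM ether under mild acid in step 12.

Step 8
Reactants: 10 2-[2-{[(2S)-1-{[tert-butyl(dimethyl)silyl]oxy}-2-methylbut-3-en-2-yl]oxy}-3-ethenyl-4-(methoxymethoxy)phenyl]-N-methoxy-N-methylacetamide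
Product: 11 2-[(2S)-2-({[tert-butyl(dimethyl)silyl]oxy}methyl)-5-(methoxymethoxy)-2-methyl-2H-chromen-8-yl]-N-methoxy-N-methylacetamide
Conditions: second-generation Grubbs catalyst (5 mol %), CH2Cl2, 40 °C
Reagents that add atoms: none
Why: Ring-closing olefin metathesis of the styrene with the vinyl group on the quaternary carbon closes ring D as the 2H-chromene with loss of ethene; the ring alkene can only be cis and the stereocentre is not involved.

Step 9
Reactants: 11 2-[(2S)-2-({[tert-butyl(dimethyl)silyl]oxy}methyl)-5-(methoxymethoxy)-2-methyl-2H-chromen-8-yl]-N-methoxy-N-methylacetamide; 12 4-hydroxy-6-methyl-2H-pyran-2-one (triacetic acid lactone)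
Product: 13 6-{3-[(2S)-2-({[tert-butyl(dimethyl)silyl]oxy}methyl)-5-(methoxymethoxy)-2-methyl-2H-chromen-8-yl]-2-oxopropyl}-4-hydroxy-2H-pyran-2-one
Conditions: 12 (2.5 equiv), LiN(iPr)2 (5.2 equiv), THF–DMPU, −78 to −20 °C; then 11, −78 to 0 °C; then 1 M HCl to pH 3, 0 °C
Reagents that add atoms: none
Why: C-acylation of the dianion of 12 at its 6-methyl carbon, the terminal and most nucleophilic site of the dienolate, by a Weinreb amide; the chelated tetrahedral adduct persists until work-up, so the acidic β-keto pyrone is never exposed to base, and the amide α-hydrogens are less acidic than those of an arylacetic ester, which limits proton transfer; the excess dianion covers what proton transfer remains.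

Step 10
Reactants: 13 6-{3-[(2S)-2-({[tert-butyl(dimethyl)silyl]oxy}methyl)-5-(methoxymethoxy)-2-methyl-2H-chromen-8-yl]-2-oxopropyl}-4-hydroxy-2H-pyran-2-one
Product: 15 2-[(2S)-2-({[tert-butyl(dimethyl)silyl]oxy}methyl)-5-(methoxymethoxy)-2-methyl-2H-chromen-8-yl]-1-(2,4,6-trihydroxyphenyl)ethan-1-one, via triketo ester chelate 14 (not isolated)
Conditions: Mg(OMe)2 (excess), MeOH, 25 to 65 °C; then 1 M HCl, 0 °C
Reagents that add atoms: none
Why: Methoxide opens the enol lactone of 13 at its carbonyl carbon to the methyl 3,5,7-trioxooctanoate 14, which divalent magnesium holds as a chelate of its β-dicarbonyl enolates. In this chelate the ketone carbonyls are masked as enolates and the ester carbon is the only electrophile left, so the doubly activated chain carbon 6 attacks chain carbon 1 in a Claisen condensation. Loss of methoxide and threefold enolisation give the phloroglucinol, which forms the C4a–C5 bond and closes ring A in the 6-exo-trig mode. The closest known reaction type is the magnesium methoxide conversion of 6-(2-oxoalkyl)-4-hydroxy-2-pyrones into acylphloroglucinols, a laboratory copy of polyketide Claisen cyclisation. No stereocentre is formed, and the quaternary C2'' has no acidic hydrogen and is untouched. The selectivity needed is Claisen folding over aldol folding (chain carbon 2 onto the C7 carbonyl, which would give a resorcylate) and over attack by the benzylic chain carbon 8; magnesium chelation secures the first and the lower acidity of the singly activated benzylic methylene the second. The MOM ether, the silyl ether and the chromene are inert to methoxide.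

Step 11
Reactants: 15 2-[(2S)-2-({[tert-butyl(dimethyl)silyl]oxy}methyl)-5-(methoxymethoxy)-2-methyl-2H-chromen-8-yl]-1-(2,4,6-trihydroxyphenyl)ethan-1-one
Product: 17 3-[(2S)-2-({[tert-butyl(dimethyl)silyl]oxy}methyl)-5-(methoxymethoxy)-2-methyl-2H-chromen-8-yl]-5,7-dihydroxy-4H-chromen-4-one, via enaminone 16 (not isolated)
Conditions: Me2NCH(OMe)2 (2 equiv), THF, 60 °C
Reagents that add atoms: N,N-dimethylformamide dimethyl acetal, COC(OC)N(C)C
Why: Standard isoflavone synthesis from a 2-hydroxydeoxybenzoin; the amide acetal condenses at the methylene between the ketone and ring B to the enaminone 16, and an ortho phenol then adds to the enamine carbon and expels dimethylamine (6-endo-trig closure of ring C); the two ortho phenols are equivalent, and mild temperature and limited reagent are used to avoid O-methylation.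

Step 12
Reactants: 17 3-[(2S)-2-({[tert-butyl(dimethyl)silyl]oxy}methyl)-5-(methoxymethoxy)-2-methyl-2H-chromen-8-yl]-5,7-dihydroxy-4H-chromen-4-one
Product: 18 5,7-dihydroxy-3-[(2S)-5-hydroxy-2-(hydroxymethyl)-2-methyl-2H-chromen-8-yl]-4H-chromen-4-one
Conditions: HCl (2 M), MeOH, rt to 40 °C
Reagents that add atoms: none
Why: Acid-catalysed acetal exchange of the aryl MOM ether and solvolysis of the primary silyl ether in methanol; the acid is kept dilute and near room temperature so that the chromene double bond is not protonated and the tertiary allylic ether does not ionise.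

## Compound list

1 | 2,4-dihydroxyphenylacetic acid | OC(=O)Cc1ccc(O)cc1O | starting material
2 | 6-hydroxy-1-benzofuran-2(3H)-one | O=C1Cc2ccc(O)cc2O1 | intermediate
3 | 6-(methoxymethoxy)-1-benzofuran-2(3H)-one | O=C1Cc2ccc(OCOC)cc2O1 | intermediate
4 | 2-[2-hydroxy-4-(methoxymethoxy)phenyl]-N-methoxy-N-methylacetamide | CON(C)C(=O)Cc1ccc(OCOC)cc1O | intermediate
5 | 2-[2-hydroxy-3-(hydroxymethyl)-4-(methoxymethoxy)phenyl]-N-methoxy-N-methylacetamide (magnesium salt in the flask) | CON(C)C(=O)Cc1ccc(OCOC)c(CO)c1O | intermediate (not isolated)
6 | 2-[3-formyl-2-hydroxy-4-(methoxymethoxy)phenyl]-N-methoxy-N-methylacetamide | CON(C)C(=O)Cc1ccc(OCOC)c(C=O)c1O | intermediate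
7 | 2-[3-ethenyl-2-hydroxy-4-(methoxymethoxy)phenyl]-N-methoxy-N-methylacetamide | CON(C)C(=O)Cc1ccc(OCOC)c(C=C)c1O | intermediate
8 | 2-methyl-2-vinyloxirane (isoprene monoepoxide, racemic) | CC1(C=C)CO1 | starting material
9 | 2-[3-ethenyl-2-{[(2S)-1-hydroxy-2-methylbut-3-en-2-yl]oxy}-4-(methoxymethoxy)phenyl]-N-methoxy-N-methylacetamide | C[C@@](CO)(C=C)Oc1c(CC(=O)N(C)OC)ccc(OCOC)c1C=C | intermediate
10 | 2-[2-{[(2S)-1-{[tert-butyl(dimethyl)silyl]oxy}-2-methylbut-3-en-2-yl]oxy}-3-ethenyl-4-(methoxymethoxy)phenyl]-N-methoxy-N-methylacetamide | C[C@@](CO[Si](C)(C)C(C)(C)C)(C=C)Oc1c(CC(=O)N(C)OC)ccc(OCOC)c1C=C | intermediate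
11 | 2-[(2S)-2-({[tert-butyl(dimethyl)silyl]oxy}methyl)-5-(methoxymethoxy)-2-methyl-2H-chromen-8-yl]-N-methoxy-N-methylacetamide | C[C@@]1(CO[Si](C)(C)C(C)(C)C)C=Cc2c(OCOC)ccc(CC(=O)N(C)OC)c2O1 | intermediate
12 | 4-hydroxy-6-methyl-2H-pyran-2-one (triacetic acid lactone) | CC1=CC(O)=CC(=O)O1 | starting material
13 | 6-{3-[(2S)-2-({[tert-butyl(dimethyl)silyl]oxy}methyl)-5-(methoxymethoxy)-2-methyl-2H-chromen-8-yl]-2-oxopropyl}-4-hydroxy-2H-pyran-2-one | C[C@@]1(CO[Si](C)(C)C(C)(C)C)C=Cc2c(OCOC)ccc(CC(=O)CC3=CC(O)=CC(=O)O3)c2O1 | intermediate (precursor of the key step)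
14 | methyl 8-[(2S)-2-({[tert-butyl(dimethyl)silyl]oxy}methyl)-5-(methoxymethoxy)-2-methyl-2H-chromen-8-yl]-3,5,7-trioxooctanoate (magnesium chelate in the flask) | C[C@@]1(CO[Si](C)(C)C(C)(C)C)C=Cc2c(OCOC)ccc(CC(=O)CC(=O)CC(=O)CC(=O)OC)c2O1 | intermediate (not isolated)
15 | 2-[(2S)-2-({[tert-butyl(dimethyl)silyl]oxy}methyl)-5-(methoxymethoxy)-2-methyl-2H-chromen-8-yl]-1-(2,4,6-trihydroxyphenyl)ethan-1-one | C[C@@]1(CO[Si](C)(C)C(C)(C)C)C=Cc2c(OCOC)ccc(CC(=O)c3c(O)cc(O)cc3O)c2O1 | intermediate (product of the key step)
16 | 2-[(2S)-2-({[tert-butyl(dimethyl)silyl]oxy}methyl)-5-(methoxymethoxy)-2-methyl-2H-chromen-8-yl]-3-(dimethylamino)-1-(2,4,6-trihydroxyphenyl)prop-2-en-1-one | C[C@@]1(CO[Si](C)(C)C(C)(C)C)C=Cc2c(OCOC)ccc(C(=CN(C)C)C(=O)c3c(O)cc(O)cc3O)c2O1 | intermediate (not isolated)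
17 | 3-[(2S)-2-({[tert-butyl(dimethyl)silyl]oxy}methyl)-5-(methoxymethoxy)-2-methyl-2H-chromen-8-yl]-5,7-dihydroxy-4H-chromen-4-one | C[C@@]1(CO[Si](C)(C)C(C)(C)C)C=Cc2c(OCOC)ccc(-c3coc4cc(O)cc(O)c4c3=O)c2O1 | intermediate
18 | 5,7-dihydroxy-3-[(2S)-5-hydroxy-2-(hydroxymethyl)-2-methyl-2H-chromen-8-yl]-4H-chromen-4-one | C[C@@]1(CO)C=Cc2c(O)ccc(-c3coc4cc(O)cc(O)c4c3=O)c2O1 | target

## Step count and risks

Total: 12 steps. Longest linear sequence: 12 steps from 1; compounds 8 and 12 are purchased.

**Step 10 (key step).** The most likely failure is misfolding of the triketo ester: aldol closure of chain carbon 2 onto the C7 carbonyl, or simple return to the pyrone. Chelate control is a fine balance, and here the ketone end carries an arylmethyl group instead of the methyl group of the closest models.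

The fallback brings ring A in ready-made; it sets out from 11 and returns at 18. Phloroglucinol is converted with MOMCl into 1,3,5-tris(methoxymethoxy)benzene F1. F1 is lithiated between two of its acetal oxygens (n-BuLi, THF, 0 °C) and added to the Weinreb amide 11 at −78 °C, which should give 2-[(2S)-2-({[tert-butyl(dimethyl)silyl]oxy}methyl)-5-(methoxymethoxy)-2-methyl-2H-chromen-8-yl]-1-[2,4,6-tris(methoxymethoxy)phenyl]ethan-1-one F2. Methanolic HCl then removes all four MOM groups and the silyl ether to give 2-[(2S)-5-hydroxy-2-(hydroxymethyl)-2-methyl-2H-chromen-8-yl]-1-(2,4,6-trihydroxyphenyl)ethan-1-one F3. Treatment of F3 with N,N-dimethylformamide dimethyl acetal as in step 11 closes ring C and gives 18 directly.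

**Step 9.** The most likely failure is proton transfer from the benzylic α-methylene of 11 to the strongly basic dianion in place of addition, so that 11 is returned unchanged.

The fallback replaces the acyl donor by an aldehyde, to which carbanions add faster than they abstract protons at low temperature; it sets out from 11 and returns at 13. Reduction of 11 with iBu2AlH (THF, −78 °C) should give 2-[(2S)-2-({[tert-butyl(dimethyl)silyl]oxy}methyl)-5-(methoxymethoxy)-2-methyl-2H-chromen-8-yl]acetaldehyde F4. Aldol addition of the dianion of 12 to F4 at −78 °C should give 6-{3-[(2S)-2-({[tert-butyl(dimethyl)silyl]oxy}methyl)-5-(methoxymethoxy)-2-methyl-2H-chromen-8-yl]-2-hydroxypropyl}-4-hydroxy-2H-pyran-2-one F5 as a mixture of carbinol epimers, which is of no consequence. Oxidation of F5 with Dess–Martin periodinane buffered with NaHCO3 gives 13.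

**Step 6.** The most likely failure is slow attack of the doubly ortho-substituted phenoxide at the tertiary allyl terminus. Re-ionisation of the tertiary allylic aryl ether by zerovalent palladium would then erode both the branched selectivity and the enantiomeric purity. The sense of induction by the ligand also has to be confirmed.

The fallback moves the etherification to the less hindered, less acidic phenol 4 and closes ring D by alkyne hydroarylation instead of metathesis; it sets out from 4 and returns at 11.
- The conditions of step 6 applied to 4 should give 2-[2-{[(2S)-1-hydroxy-2-methylbut-3-en-2-yl]oxy}-4-(methoxymethoxy)phenyl]-N-methoxy-N-methylacetamide F6.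
- Silylation as in step 7 gives 2-[2-{[(2S)-1-{[tert-butyl(dimethyl)silyl]oxy}-2-methylbut-3-en-2-yl]oxy}-4-(methoxymethoxy)phenyl]-N-methoxy-N-methylacetamide F7.
- Cleavage of the vinyl group (OsO4 cat., NaIO4, 2,6-lutidine, dioxane–water) gives 2-[2-{[(2R)-1-{[tert-butyl(dimethyl)silyl]oxy}-2-methyl-3-oxopropan-2-yl]oxy}-4-(methoxymethoxy)phenyl]-N-methoxy-N-methylacetamide F8. Its α-carbon is quaternary and cannot epimerise; the descriptor changes only because the priorities change.
- The Ohira–Bestmann reagent (K2CO3, MeOH) gives 2-[2-{[(2S)-1-{[tert-butyl(dimethyl)silyl]oxy}-2-methylbut-3-yn-2-yl]oxy}-4-(methoxymethoxy)phenyl]-N-methoxy-N-methylacetamide F9.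
- Ph3PAuNTf2 (CH2Cl2, rt) should cyclise F9 at the only free ortho carbon in the 6-endo mode to give 11.

**Step 4.** The most likely failure is stalling at the hydroxymethyl stage or no attack at all, because the only free ortho carbon lies between the phenoxide and the MOM ether and is crowded.

The fallback delivers the carbon substituent by a sigmatropic shift and carries a propenyl group in place of the vinyl group; it sets out from 4 and returns at 11.
- Allylation of 4 (allyl bromide, K2CO3, acetone) gives N-methoxy-2-[4-(methoxymethoxy)-2-(prop-2-en-1-yloxy)phenyl]-N-methylacetamide F10.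
- Aromatic Claisen rearrangement (N,N-diethylaniline, 180 °C) to the only free ortho carbon gives 2-[2-hydroxy-4-(methoxymethoxy)-3-(prop-2-en-1-yl)phenyl]-N-methoxy-N-methylacetamide F11.
- Isomerisation with RuClH(CO)(PPh3)3 (toluene, 80 °C) gives 2-{2-hydroxy-4-(methoxymethoxy)-3-[(1E)-prop-1-en-1-yl]phenyl}-N-methoxy-N-methylacetamide F12.
- The conditions of step 6 give 2-{2-{[(2S)-1-hydroxy-2-methylbut-3-en-2-yl]oxy}-4-(methoxymethoxy)-3-[(1E)-prop-1-en-1-yl]phenyl}-N-methoxy-N-methylacetamide F13.
- The conditions of step 7 give 2-{2-{[(2S)-1-{[tert-butyl(dimethyl)silyl]oxy}-2-methylbut-3-en-2-yl]oxy}-4-(methoxymethoxy)-3-[(1E)-prop-1-en-1-yl]phenyl}-N-methoxy-N-methylacetamide F14.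
- The conditions of step 8 close ring D with loss of propene and give 11.

## Further compounds

F1 | step 10 | 1,3,5-tris(methoxymethoxy)benzene | COCOc1cc(OCOC)cc(OCOC)c1
F2 | step 10 | 2-[(2S)-2-({[tert-butyl(dimethyl)silyl]oxy}methyl)-5-(methoxymethoxy)-2-methyl-2H-chromen-8-yl]-1-[2,4,6-tris(methoxymethoxy)phenyl]ethan-1-one | C[C@@]1(CO[Si](C)(C)C(C)(C)C)C=Cc2c(OCOC)ccc(CC(=O)c3c(OCOC)cc(OCOC)cc3OCOC)c2O1
F3 | step 10 | 2-[(2S)-5-hydroxy-2-(hydroxymethyl)-2-methyl-2H-chromen-8-yl]-1-(2,4,6-trihydroxyphenyl)ethan-1-one | C[C@@]1(CO)C=Cc2c(O)ccc(CC(=O)c3c(O)cc(O)cc3O)c2O1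
F4 | step 9 | 2-[(2S)-2-({[tert-butyl(dimethyl)silyl]oxy}methyl)-5-(methoxymethoxy)-2-methyl-2H-chromen-8-yl]acetaldehyde | C[C@@]1(CO[Si](C)(C)C(C)(C)C)C=Cc2c(OCOC)ccc(CC=O)c2O1
F5 | step 9 | 6-{3-[(2S)-2-({[tert-butyl(dimethyl)silyl]oxy}methyl)-5-(methoxymethoxy)-2-methyl-2H-chromen-8-yl]-2-hydroxypropyl}-4-hydroxy-2H-pyran-2-one (both carbinol epimers) | C[C@@]1(CO[Si](C)(C)C(C)(C)C)C=Cc2c(OCOC)ccc(CC(O)CC3=CC(O)=CC(=O)O3)c2O1
F6 | step 6 | 2-[2-{[(2S)-1-hydroxy-2-methylbut-3-en-2-yl]oxy}-4-(methoxymethoxy)phenyl]-N-methoxy-N-methylacetamide | C[C@@](CO)(C=C)Oc1cc(OCOC)ccc1CC(=O)N(C)OC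
F7 | step 6 | 2-[2-{[(2S)-1-{[tert-butyl(dimethyl)silyl]oxy}-2-methylbut-3-en-2-yl]oxy}-4-(methoxymethoxy)phenyl]-N-methoxy-N-methylacetamide | C[C@@](CO[Si](C)(C)C(C)(C)C)(C=C)Oc1cc(OCOC)ccc1CC(=O)N(C)OC
F8 | step 6 | 2-[2-{[(2R)-1-{[tert-butyl(dimethyl)silyl]oxy}-2-methyl-3-oxopropan-2-yl]oxy}-4-(methoxymethoxy)phenyl]-N-methoxy-N-methylacetamide | C[C@@](CO[Si](C)(C)C(C)(C)C)(C=O)Oc1cc(OCOC)ccc1CC(=O)N(C)OC
F9 | step 6 | 2-[2-{[(2S)-1-{[tert-butyl(dimethyl)silyl]oxy}-2-methylbut-3-yn-2-yl]oxy}-4-(methoxymethoxy)phenyl]-N-methoxy-N-methylacetamide | C[C@@](CO[Si](C)(C)C(C)(C)C)(C#C)Oc1cc(OCOC)ccc1CC(=O)N(C)OC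
F10 | step 4 | N-methoxy-2-[4-(methoxymethoxy)-2-(prop-2-en-1-yloxy)phenyl]-N-methylacetamide | C=CCOc1cc(OCOC)ccc1CC(=O)N(C)OC
F11 | step 4 | 2-[2-hydroxy-4-(methoxymethoxy)-3-(prop-2-en-1-yl)phenyl]-N-methoxy-N-methylacetamide | C=CCc1c(O)c(CC(=O)N(C)OC)ccc1OCOC
F12 | step 4 | 2-{2-hydroxy-4-(methoxymethoxy)-3-[(1E)-prop-1-en-1-yl]phenyl}-N-methoxy-N-methylacetamide | C/C=C/c1c(O)c(CC(=O)N(C)OC)ccc1OCOC
F13 | step 4 | 2-{2-{[(2S)-1-hydroxy-2-methylbut-3-en-2-yl]oxy}-4-(methoxymethoxy)-3-[(1E)-prop-1-en-1-yl]phenyl}-N-methoxy-N-methylacetamide | C[C@@](CO)(C=C)Oc1c(CC(=O)N(C)OC)ccc(OCOC)c1/C=C/C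
F14 | step 4 | 2-{2-{[(2S)-1-{[tert-butyl(dimethyl)silyl]oxy}-2-methylbut-3-en-2-yl]oxy}-4-(methoxymethoxy)-3-[(1E)-prop-1-en-1-yl]phenyl}-N-methoxy-N-methylacetamide | C[C@@](CO[Si](C)(C)C(C)(C)C)(C=C)Oc1c(CC(=O)N(C)OC)ccc(OCOC)c1/C=C/C
A1 | alternative 1 | (3E)-4-[5,7-bis(methoxymethoxy)-4-oxo-4H-chromen-3-yl]-1-diazobut-3-en-2-one | [N-]=[N+]=CC(=O)/C=C/c1coc2cc(OCOC)cc(OCOC)c2c1=O
A2 | alternative 1 | ({4-[(2R)-2-methyloxiran-2-yl]but-1-yn-1-yl}oxy)tri(propan-2-yl)silane | C[C@@]1(CCC#CO[Si](C(C)C)(C(C)C)C(C)C)CO1
A3 | alternative 1 | 3-{2-hydroxy-3-[2-((2R)-2-methyloxiran-2-yl)ethyl]-4-[tri(propan-2-yl)silyloxy]phenyl}-5,7-bis(methoxymethoxy)-4H-chromen-4-one | C[C@@]1(CCc2c(O)c(-c3coc4cc(OCOC)cc(OCOC)c4c3=O)ccc2O[Si](C(C)C)(C(C)C)C(C)C)CO1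
A4 | alternative 2 | 2-{[(2S)-1-(methoxymethoxy)-2-methylbut-3-yn-2-yl]oxy}-4-(methoxymethoxy)benzaldehyde | C[C@@](COCOC)(C#C)Oc1cc(OCOC)ccc1C=O
A5 | alternative 2 | (2S)-5-(methoxymethoxy)-2-[(methoxymethoxy)methyl]-2-methyl-2H-chromene-8-carbaldehyde | C[C@@]1(COCOC)C=Cc2c(OCOC)ccc(C=O)c2O1
A6 | alternative 3 | 2-[(2S)-5-(methoxymethoxy)-2-[(methoxymethoxy)methyl]-2-methyl-2H-chromen-8-yl]acetaldehyde | C[C@@]1(COCOC)C=Cc2c(OCOC)ccc(CC=O)c2O1
A7 | alternative 3 | 4-{(E)-2-[(2S)-5-(methoxymethoxy)-2-[(methoxymethoxy)methyl]-2-methyl-2H-chromen-8-yl]ethenyl}morpholine | C[C@@]1(COCOC)C=Cc2c(OCOC)ccc(/C=C/N3CCOCC3)c2O1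
A8 | alternative 3 | 2,4,6-tris(acetyloxy)benzoyl chloride | CC(=O)Oc1cc(OC(C)=O)c(C(=O)Cl)c(OC(C)=O)c1
A9 | alternative 3 | 5,7-dihydroxy-3-[(2S)-5-(methoxymethoxy)-2-[(methoxymethoxy)methyl]-2-methyl-2H-chromen-8-yl]-4H-chromen-4-one | C[C@@]1(COCOC)C=Cc2c(OCOC)ccc(-c3coc4cc(O)cc(O)c4c3=O)c2O1
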